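A curve fitted through the south run can be carried forward without limit, yet its readings stop at 80.0 min, and cedar and elm stop at 4.0 h, 3.00 times as late.

in all of them: substrate 0.010 M; free catalyst 0.15 mol%

| charge | reagent | scavenger | remark | time |
|---|---|---|---|---|
| south | 1.8 equiv | 0.50 equiv | run made earlier |  |
| cedar | 1.20 equiv | 0.500 equiv |  | 4.0 h |
| elm | 1.20 equiv | 0.650 equiv |  | 4.0 h |

- south (time / min: substrate / %, product / %): 6.00: 99.2, 1.5; 15.0: 96.0, 5.1; 40.0: 87.9, 8.4; 80.0: 79.0, 17.1

(standard deviation of a reading: 1 percentage point)

- part of the substrate that has reacted at the end, cedar
- part of the substrate that has reacted at the end, elm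
- what raising the equivalents of scavenger from its lowest to its highest value here does to the part of the substrate that has reacted (changes below 5 percentage points count as none) (it falls / it rises / no change)

- what has gone from substrate into another species counts as reacted, even if it can come back

1. Slope. In the south run, the fraction of substrate left falls to 79.0% by 80.0 min. Read as first-order decay, this gives a half-life of 3.92 h.

2. Knees. That curve passes 40.0 min at 88.9%, against a reading of 87.9%. The gap of 0.98 percentage points is about the scatter, so no knee can be read.

3. Cedar. My own assumption is that the rate follows the reagent charge. Cedar's half-life then stretches to 5.88 h, and its curve starts at a slope of 0.118 h⁻¹ of the charge.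

4. Crossing. Substrate would reach a fraction of 0.5 at that half-life, which is later than cedar's stop. By this estimate cedar ends before the crossing, at a count of half-lives, the time over the half-life, of 0.680.

5. Level. Taken one to one, the reagent charge of 1.20 equiv exceeds the substrate, so I take substrate as the limiting reagent, with its curve running towards zero. By this estimate, cedar keeps 62.4% at the stop, so 37.6% has reacted. Scavenger has no term in this count, so my figure for elm is the same and I expect no change.

6. Forecast. It gives 36% for cedar, 33% for elm and no change, both figures below my 37.6%, and says: “Nothing here tests the reagent order or the scavenger's role, so cedar and elm are extrapolations.”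

7. Result. The flasks give 37.2% for cedar and 36.4% for elm, so the trend is no change, with a change of −0.81 points.

    substrate + free catalyst → catalyst intermediate A (k = 40600 L mol⁻¹ h⁻¹)
    2 catalyst intermediate B → spent catalyst (k = 1.10 × 10⁵ L mol⁻¹ h⁻¹)
    reagent + catalyst intermediate A ⇌ catalyst intermediate B (K = 62.0 L mol⁻¹, k = 24300 L mol⁻¹ h⁻¹)
    catalyst intermediate B → released group + catalyst intermediate C (k = 381 h⁻¹)
    catalyst intermediate C → free catalyst + product (k = 1380 h⁻¹)
    substrate + released group ⇌ idle adduct, settled at all times (K = 76.3 L mol⁻¹)
    scavenger + released group → scavenged by-product (k = 294 L mol⁻¹ h⁻¹)

The count's 37.6% stands 0.40 points above cedar, although cedar holds 29.5% of its catalyst as spent catalyst, which the count does not contain. Changing the reagent alone takes the south run, without its scatter, at its last reading from 19.9% to 17.0%. From cedar to elm, product stays at 33.7% while idle adduct goes from 3.46% to 2.61%. The neighbour flask is elm with 0.6 mol% of free catalyst. Scaling the count by the loading gives 2.72 half-lives and 15.2% of substrate left. That neighbour flask keeps 19% of its substrate unbound, with 47.2% of its catalyst spent.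

(The runs stem from a simulated flask from invented constants.)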